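The cyclopentane (C9, C11, C12, C13, C14) is opened at C9–C11 and C12–C13, so that C11–C12 arrive as phenyl vinyl sulfone. The feature used is that this ring hangs on quaternary C9 of the cis-fused cyclobutane (C8, C9, C14, C15) and ends at the C13 methyl carbinol, with C11 and the C14 acetyl group on one cyclobutane face. In one cathodic operation the C9 N-acyloxyphthalimide gives the C9 radical, which adds to the sulfone; the adduct radical is reduced and the carbanion closes onto the acetyl group. The precursor is the tricyclic [2+2] photoadduct carrying this ester, the C14 acetyl group and an unprotected C7 ketone, which lies trans to C11 and cannot interfere.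

Key step: step 13

Remark: atoms carry labdane numbers (ring A C1–C5 and C10, ring B C5–C10; the carboxyl carbon on C9 is lost as CO2), and in the cyclization product the sulfonyl group is assumed on the convex face, cis to the C13 oxygen, as one bridging magnesium ion requires; that centre becomes a methylene one step later.

Step 1
Reactants: 1 (+)-sclareolide
Product: 2 11-hydroxysclareolide
Conditions: KN(SiMe3)2, THF, −78 °C; 2-(phenylsulfonyl)-3-phenyloxaziridine, −78 °C; aqueous work-up
Reagents that add atoms: 2-(phenylsulfonyl)-3-phenyloxaziridine, O=S(=O)(c1ccccc1)N1OC1c1ccccc1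
Why: Davis α-hydroxylation of the lactone enolate, in which oxygen should arrive on the lactone face that carries H-9 (away from the C8 and C10 methyl groups); the new C11 centre is destroyed in step 3.

Step 2
Reactants: 2 11-hydroxysclareolide
Product: 3 8α,11,12-triol
Conditions: LiAlH4, THF, 0 °C to reflux; Fieser work-up
Reagents that add atoms: none
Why: Hydride reduction of the lactone to the primary alcohol and the tertiary C8 alcohol touches no stereocentre.

Step 3
Reactants: 3 8α,11,12-triol
Product: 4 8α-hydroxy C11 aldehyde
Conditions: NaIO4, THF/H2O, 0 °C to rt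
Reagents that add atoms: none
Why: Periodate glycol cleavage of the C11–C12 diol removes C12 as formaldehyde and leaves the tertiary C8 alcohol, which is not part of a 1,2-diol.

Step 4
Reactants: 4 8α-hydroxy C11 aldehyde
Product: 5 C8=C9 enal
Conditions: p-TsOH·H2O (cat.), toluene, reflux (Dean–Stark)
Reagents that add atoms: none
Why: Acid-catalysed dehydration of the tertiary β-hydroxy aldehyde (E1 with equilibration through the dienol) should converge on the conjugated tetrasubstituted C8=C9 enal, the β-cyclocitral-type isomer.

Step 5
Reactants: 5 C8=C9 enal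
Product: 6 C8=C9 C11 acid
Conditions: NaClO2, NaH2PO4, 2-methylbut-2-ene, t-BuOH/H2O, rt
Reagents that add atoms: sodium chlorite, [Na+].[O-]Cl=O
Why: Pinnick oxidation converts the hindered conjugated aldehyde into the acid without touching the tetrasubstituted alkene, hypochlorous acid being trapped by the added alkene.

Step 6
Reactants: 6 C8=C9 C11 acid
Product: 7 7-oxo C8=C9 C11 acid
Conditions: CrO3, AcOH/Ac2O, 10 °C to rt
Reagents that add atoms: chromium trioxide, O=[Cr](=O)=O
Why: Chromium-mediated allylic oxidation should take the only allylic methylene (C7) to the ketone, the same γ-oxidation that turns cyclohex-1-enecarboxylic acid derivatives into their 3-oxo compounds, while the C8 methyl group is the slower primary position.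

Step 7
Reactants: 7 7-oxo C8=C9 C11 acid
Product: 8 benzyl 7-oxo C8=C9 C11 ester
Conditions: BnBr, K2CO3, DMF, rt
Reagents that add atoms: benzyl bromide, BrCc1ccccc1
Why: Carboxylate alkylation (SN2 at the benzylic carbon) does not depend on crowding at the acyl carbon and gives an ester that is later removed by hydrogenolysis, again without attack at that carbon.

Step 8
Reactants: 9 but-3-en-2-one
Product: 10 2-methyl-2-vinyl-1,3-dioxolane
Conditions: 1,2-bis(trimethylsilyloxy)ethane, TMSOTf (cat.), CH2Cl2, −78 °C
Reagents that add atoms: 1,2-bis(trimethylsilyloxy)ethane, C[Si](C)(C)OCCO[Si](C)(C)C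
Why: Noyori ketalization protects the enone carbonyl at low temperature without conjugate addition or double-bond migration.

Step 9
Reactants: 8 benzyl 7-oxo C8=C9 C11 ester; 10 2-methyl-2-vinyl-1,3-dioxolane
Product: 11 tricyclic photoadduct
Conditions: hν (350 nm, Pyrex), 10 (10 equiv), CH2Cl2, −40 °C
Reagents that add atoms: none
Why: Enone–alkene [2+2] photocycloaddition through the enone triplet, in which the alkyl-type alkene should add head-to-tail (its substituted carbon to the β-carbon C9, CH2 to C8) on the α face anti to the axial C10 methyl group to give the cis 6–4 fusion, with the dioxolanyl group on the cyclobutane face away from C10 and cis to the ester; a minor C14 epimer is removed by chromatography.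

Step 10
Reactants: 11 tricyclic photoadduct
Product: 12 tricyclic C9 acid
Conditions: H2 (1 atm), Pd/C (10%), EtOAc, rt
Reagents that add atoms: none
Why: Hydrogenolysis cleaves the benzyl–oxygen bond, so the very hindered ester is opened without nucleophilic attack, and ketal and ketone are inert.

Step 11
Reactants: 12 tricyclic C9 acid; 13 N-hydroxyphthalimide
Product: 15 ketal-protected C9 N-acyloxyphthalimide, via acid chloride 14 (not isolated)
Conditions: 1-chloro-N,N,2-trimethylprop-1-en-1-amine, CH2Cl2, 0 °C to rt; then 13, Et3N, DMAP (cat.), 0 °C to rt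
Reagents that add atoms: none
Why: The Ghosez reagent gives the acid chloride under neutral conditions (ketal intact), which acylates the N-hydroxyphthalimide anion; the C13 carbonyl is still masked, so the cis-disposed ketone cannot divert the activated acid into a pseudo-ester.

Step 12
Reactants: 15 ketal-protected C9 N-acyloxyphthalimide
Product: 16 C9 N-acyloxyphthalimide with C14 acetyl and C7 ketone
Conditions: TFA/H2O (9:1), CH2Cl2, 0 °C
Reagents that add atoms: water, O
Why: Acid-catalysed ketal hydrolysis frees the methyl ketone, while N-acyloxyphthalimides tolerate aqueous acid and the C9 carbonyl is shielded by the quaternary centres around it.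

Step 13
Reactants: 16 C9 N-acyloxyphthalimide with C14 acetyl and C7 ketone; 17 phenyl vinyl sulfone
Product: 19 tetracyclic C12-phenylsulfonyl C13 carbinol, via open-chain sulfonyl carbanion 18 (not isolated)
Conditions: undivided cell, graphite-felt cathode, Mg anode, n-Bu4NClO4 (0.1 M), DMF/THF (1:1), 17 (3 equiv), constant current (about 2.5 F/mol), 0 °C; then 0.5 M HCl
Reagents that add atoms: none
Why: Proposed new method: cathodic one-electron reduction of the N-acyloxyphthalimide releases CO2 and phthalimide anion and leaves the tertiary C9 radical, which adds to the unsubstituted terminus of 17 (C9–C11), and the α-sulfonyl radical so formed is reduced at the same potential to carbanion 18, which attacks the carbonyl carbon of the acetyl group (C12–C13); the closest known reaction type is the reductive decarboxylative Giese addition of redox-active esters with radical–polar crossover and anionic trapping, which has not been shown with an aldol-type ring closure as one cascade. The cyclopentane (C9, C11, C12, C13, C14) closes in the 5-exo-trig mode with the carbanion as nucleophile. C9 can only be attacked on the β face, because the cyclobutane enforces the cis 6–4 fusion, and this places C11 cis to the acetyl group on the four-membered ring. C13 and C12 should be set by a magnesium ion that bridges a sulfonyl oxygen and the carbonyl oxygen on the convex face of the forming bicyclo[3.2.0]heptane, which puts sulfonyl and alkoxide cis and turns the methyl group over the cyclobutane. The step needs reduction of the ester in preference to both ketones and to 17, which its much less negative reduction potential secures, and it needs the carbanion to choose the C13 carbonyl, which is secured because the C7 carbonyl sits trans to C11 across the cyclobutane and cannot be reached.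

Step 14
Reactants: 19 tetracyclic C12-phenylsulfonyl C13 carbinol
Product: 20 tetracyclic C13 carbinol C7 ketone
Conditions: sodium amalgam (6% Na), Na2HPO4, MeOH/THF, −20 °C
Reagents that add atoms: none
Why: Reductive desulfonylation by two-electron transfer, with protonation of the C12 carbanion by methanol faster than loss of hydroxide; the phosphate buffer suppresses retro-aldol opening and the hindered C7 ketone is expected to survive at low temperature.

Step 15
Reactants: 20 tetracyclic C13 carbinol C7 ketone
Product: 21 C13 trimethylsilyl ether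
Conditions: N-(trimethylsilyl)imidazole, CH2Cl2, rt
Reagents that add atoms: N-(trimethylsilyl)imidazole, C[Si](C)(C)n1ccnc1
Why: Neutral silylation caps the tertiary alcohol so that the enolate acetylation of the next step cannot acylate it, and ketones are not enolized by this reagent.

Step 16
Reactants: 21 C13 trimethylsilyl ether
Product: 22 C6=C7 enol acetate
Conditions: KN(SiMe3)2, THF, −78 °C; Ac2O, −78 to 0 °C
Reagents that add atoms: acetic anhydride, CC(=O)OC(C)=O
Why: C6 is the only enolizable position of the C7 ketone (C8 is quaternary), and potassium enolates are acetylated on oxygen by acetic anhydride to give the enol acetate.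

Step 17
Reactants: 22 C6=C7 enol acetate
Product: 23 6α,7α-epoxy 7β-acetate
Conditions: dimethyldioxirane (acetone solution), CH2Cl2, −20 to 0 °C
Reagents that add atoms: dimethyldioxirane, CC1(C)OO1
Why: Epoxidation of the electron-rich enol acetate by the neutral dioxirane should occur on the α face, because the β face of C6–C7 is screened by the C4, C8 and C10 methyl groups, which sets C6 and C7 (epoxide oxygen α, acetoxy β).

Step 18
Reactants: 23 6α,7α-epoxy 7β-acetate
Product: 25 target 6β-acetoxy 7-ketone (CNP0330581.1), via trimethylsilyl ether 24 (not isolated)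
Conditions: toluene, 110 °C (sealed, base-washed glass); then 0.5 M HCl, THF, 0 °C
Reagents that add atoms: none
Why: Thermal enol ester epoxide rearrangement, in which the acetoxy group on C7 shifts intramolecularly to C6 from the face opposite the epoxide oxygen while C7 becomes the ketone, so C6 is inverted to the axial 6β-acetate stereospecifically under neutral conditions; dilute acid then removes the labile tertiary silyl ether without enolizing the ketone.

Compound list
1 | (+)-sclareolide | O=C1C[C@H]2[C@@](C)(CC[C@H]3C(C)(C)CCC[C@]23C)O1 | starting material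
2 | 11-hydroxysclareolide (OH on the lactone α-carbon, syn to H-9) | O=C1[C@@H](O)[C@H]2[C@@](C)(CC[C@H]3C(C)(C)CCC[C@]23C)O1 | intermediate
3 | 13,14,15,16-tetranorlabdane-8α,11,12-triol | OC[C@@H](O)[C@H]1[C@](C)(O)CC[C@H]2C(C)(C)CCC[C@]12C | intermediate
4 | 8α-hydroxy-12,13,14,15,16-pentanorlabdan-11-al (9β-formyl, 9α-H) | O=C[C@H]1[C@](C)(O)CC[C@H]2C(C)(C)CCC[C@]12C | intermediate
5 | 12,13,14,15,16-pentanorlabd-8-en-11-al (5α-H, 10β-methyl) | O=CC1=C(C)CC[C@H]2C(C)(C)CCC[C@]12C | intermediate
6 | 12,13,14,15,16-pentanorlabd-8-en-11-oic acid | OC(=O)C1=C(C)CC[C@H]2C(C)(C)CCC[C@]12C | intermediate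
7 | 7-oxo-12,13,14,15,16-pentanorlabd-8-en-11-oic acid | OC(=O)C1=C(C)C(=O)C[C@H]2C(C)(C)CCC[C@]12C | intermediate
8 | benzyl 7-oxo-12,13,14,15,16-pentanorlabd-8-en-11-oate | O=C(OCc1ccccc1)C1=C(C)C(=O)C[C@H]2C(C)(C)CCC[C@]12C | intermediate
9 | but-3-en-2-one | C=CC(C)=O | starting material
10 | 2-methyl-2-vinyl-1,3-dioxolane | C=CC1(C)OCCO1 | intermediate
11 | tricyclic photoadduct: benzyl ester on C9 (β), 8β-methyl, cyclobutane C8–C9–C14–C15 on the α face, C14 carrying the 2-methyl-1,3-dioxolan-2-yl group cis to the ester, C7 ketone | C1C(=O)[C@@]2(C)C[C@H](C3(C)OCCO3)[C@@]2(C(=O)OCc3ccccc3)[C@@]2(C)CCCC(C)(C)[C@H]12 | intermediate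
12 | carboxylic acid of 11 | C1C(=O)[C@@]2(C)C[C@H](C3(C)OCCO3)[C@@]2(C(=O)O)[C@@]2(C)CCCC(C)(C)[C@H]12 | intermediate
13 | N-hydroxyphthalimide | ON1C(=O)c2ccccc2C1=O | starting material
14 | acid chloride of 12 | C1C(=O)[C@@]2(C)C[C@H](C3(C)OCCO3)[C@@]2(C(Cl)=O)[C@@]2(C)CCCC(C)(C)[C@H]12 | intermediate
15 | N-acyloxyphthalimide of 12 (C13 still the dioxolane) | C1C(=O)[C@@]2(C)C[C@H](C3(C)OCCO3)[C@@]2(C(=O)ON3C(=O)c4ccccc4C3=O)[C@@]2(C)CCCC(C)(C)[C@H]12 | intermediate
16 | tricyclic C9 N-acyloxyphthalimide with C14 acetyl (cis to the ester on the cyclobutane) and C7 ketone | C1C(=O)[C@@]2(C)C[C@H](C(C)=O)[C@@]2(C(=O)ON3C(=O)c4ccccc4C3=O)[C@@]2(C)CCCC(C)(C)[C@H]12 | intermediate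
17 | phenyl vinyl sulfone | C=CS(=O)(=O)c1ccccc1 | starting material
18 | open-chain α-sulfonyl carbanion (C9–CH2–CH(−)–SO2Ph, acetyl still on C14) | C1C(=O)[C@@]2(C)C[C@H](C(C)=O)[C@@]2(C[CH-]S(=O)(=O)c3ccccc3)[C@@]2(C)CCCC(C)(C)[C@H]12 | intermediate
19 | tetracyclic C13 methyl carbinol with C12 phenylsulfonyl group (OH and sulfonyl cis, on the convex face; C13 methyl over the cyclobutane), C7 ketone | C1C(=O)[C@@]2(C)C[C@H]3[C@@]2(C[C@H](S(=O)(=O)c4ccccc4)[C@]3(C)O)[C@@]2(C)CCCC(C)(C)[C@H]12 | intermediate
20 | tetracyclic C13 methyl carbinol, C7 ketone (C12 methylene) | C1C(=O)[C@@]2(C)C[C@H]3[C@@]2(CC[C@]3(C)O)[C@@]2(C)CCCC(C)(C)[C@H]12 | intermediate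
21 | C13 trimethylsilyl ether of 20 | C1C(=O)[C@@]2(C)C[C@H]3[C@@]2(CC[C@]3(C)O[Si](C)(C)C)[C@@]2(C)CCCC(C)(C)[C@H]12 | intermediate
22 | C6=C7 enol acetate of 21 | C1=C(OC(C)=O)[C@@]2(C)C[C@H]3[C@@]2(CC[C@]3(C)O[Si](C)(C)C)[C@@]2(C)CCCC(C)(C)[C@H]12 | intermediate
23 | 6α,7α-epoxide of 22 (7β-acetoxy) | [C@H]1(O3)[C@]3(OC(C)=O)[C@@]2(C)C[C@H]4[C@@]2(CC[C@]4(C)O[Si](C)(C)C)[C@@]2(C)CCCC(C)(C)[C@H]12 | intermediate
24 | C13 trimethylsilyl ether of the target (6β-acetoxy, 7-ketone) | CC(=O)O[C@@H]1C(=O)[C@@]2(C)C[C@H]3[C@@]2(CC[C@]3(C)O[Si](C)(C)C)[C@@]2(C)CCCC(C)(C)[C@H]12 | intermediate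
25 | CNP0330581.1 (6β-acetoxy, 7-ketone, C13 methyl carbinol) | CC(=O)O[C@@H]1C(=O)[C@@]2(C)C[C@H]3[C@@]2(CC[C@]3(C)O)[C@@]2(C)CCCC(C)(C)[C@H]12 | target

Total step count: 18. Longest linear sequence: 17 steps (steps 1–7 and 9–18; step 8 is a one-step side branch).

Steps most likely to fail

Step 13. What may go wrong: proton transfer from the methyl ketone to the sulfonyl carbanion, or hydrogen-atom capture by the adduct radical, before the ring closes, and incomplete facial control at C13. Fallback with known chemistry, from 16 and 17: a visible-light reductive decarboxylative Giese addition (Ru(bpy)3(PF6)2 cat., Hantzsch ester, blue LEDs, CH2Cl2) should give the open-chain keto sulfone F1. Treatment of F1 with LiN(SiMe3)2 in THF (−78 to 0 °C) lets the sulfonyl carbanion form by proton exchange and add to the cis-disposed acetyl group as a lithium chelate. This intramolecular sulfone–ketone aldol addition should return to 19.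

Step 9. What may go wrong: bonding of the substituted alkene carbon to C8 instead of C9 (head-to-head orientation), trans ring fusion, or an unfavourable epimer ratio at C14. Fallback, from 8: irradiation with 1,1-diethoxyethene, whose two alkoxy groups direct the acetal carbon to C9, should give the cyclobutanone diethyl acetal F2. PPTS in wet acetone then gives the cyclobutanone F3. A Wittig reaction of this strained ketone with (1-methoxyethylidene)triphenylphosphorane gives the enol ether F4. Dilute acid followed by DBU equilibration gives the methyl ketone F5, with the acetyl group on the cyclobutane face away from C10. Selective ketalization of the unhindered methyl ketone (1,2-bis(trimethylsilyloxy)ethane, TMSOTf cat., −78 °C) returns to 11.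

Step 18. What may go wrong: acid-catalysed opening of the epoxy acetate, which returns the acetate to the α face (retention), or failure of the shift toward the crowded β face. Fallback, from 20: autoxidation (KOC(CH3)3, O2, t-BuOH/THF) should give the diosphenol F6. Ac2O in pyridine at 0 °C acetylates only the enol hydroxyl and gives the enol acetate F7. Catalytic hydrogenation (H2, Pd/C, EtOAc) should add both hydrogens to C5 and C6 from the α face, setting the trans ring fusion and the 6β-acetate together and returning directly to 25.

Further compounds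
F1 | step 13 | open-chain keto sulfone (C9–CH2CH2SO2Ph, C14 acetyl, C7 ketone) | C1C(=O)[C@@]2(C)C[C@H](C(C)=O)[C@@]2(CCS(=O)(=O)c3ccccc3)[C@@]2(C)CCCC(C)(C)[C@H]12
F2 | step 9 | photoadduct with C14 as diethyl acetal (benzyl ester, C7 ketone) | C1C(=O)[C@@]2(C)CC(OCC)(OCC)[C@@]2(C(=O)OCc3ccccc3)[C@@]2(C)CCCC(C)(C)[C@H]12
F3 | step 9 | C14 cyclobutanone (benzyl ester, C7 ketone) | C1C(=O)[C@@]2(C)CC(=O)[C@@]2(C(=O)OCc3ccccc3)[C@@]2(C)CCCC(C)(C)[C@H]12
F4 | step 9 | C14 (1-methoxyethylidene) enol ether, mixture of double-bond isomers | C1C(=O)[C@@]2(C)CC(=C(C)OC)[C@@]2(C(=O)OCc3ccccc3)[C@@]2(C)CCCC(C)(C)[C@H]12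
F5 | step 9 | C14 acetyl benzyl ester (acetyl cis to the ester, C7 ketone) | C1C(=O)[C@@]2(C)C[C@H](C(C)=O)[C@@]2(C(=O)OCc3ccccc3)[C@@]2(C)CCCC(C)(C)[C@H]12
F6 | step 18 | diosphenol (6-hydroxy-5-en-7-one, free C13 carbinol) | C1(O)C(=O)[C@@]2(C)C[C@H]3[C@@]2(CC[C@]3(C)O)[C@@]2(C)CCCC(C)(C)C=12
F7 | step 18 | diosphenol acetate (6-acetoxy-5-en-7-one, free C13 carbinol) | C1(OC(C)=O)C(=O)[C@@]2(C)C[C@H]3[C@@]2(CC[C@]3(C)O)[C@@]2(C)CCCC(C)(C)C=12
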